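Remarks on the chemistry: the formyl carbon on C3 is called C16. S-tert-butyl thioacetate (18) is assumed to be purchasable, like the four principal starting materials. The sense of induction in steps 1 and 10 is assigned from the accepted transition-state models of these catalysts.

## Analysis of the target

The target is a C20 monocyclic diacetate. A nine-carbon chain runs from the enol acetate carbon C1 through the fully substituted C3 to C9 and ends at C10 of a 2,6,6-trimethylcyclohex-2-ene ring (C10–C15), the only ring. There are two stereocentres: C3 (R), which carries the tertiary acetate, the formyl group C16, the C1=C2 enol acetate and the C4 chain, and the ring methine C10 (S). Seven bonds, among them the C6=C7 alkene, lie between them, so neither can direct the other and each must be set by absolute control. Both chain alkenes are E: the C1=C2 enol acetate and the trisubstituted C6=C7 alkene, whose C7 bears a methyl group and which sits between two saturated two-carbon spacers. The groups around C3 are the delicate part. The enol acetate is an acylating agent that is labile to base and nucleophiles. The α-acetoxy aldehyde cannot enolise but can suffer acyl shift or α-ketol rearrangement. In any precursor with a free C1 aldehyde the oxygen on C3 is β to an enolisable carbonyl and can be eliminated. The ring alkene must stay at C11–C12, since acid moves it into the tetrasubstituted position, and C10 is a hindered methine between a quaternary carbon and an alkene carbon. The strategy rests on the C7–C8 bond. C7 is the methyl-bearing sp2 carbon of the E-alkene and C8 an unbranched sp3 carbon, so the bond can be formed between a geometrically defined alkenyl iodide (C1–C7 and C16, holding C3) and a C8 radical released from a carboxylic acid (C8–C15, holding C10).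

## Retrosynthetic reasoning

**End game, 33 back to 27.** The two acetate C–O bonds are cut and C1 and C16 are lowered to the alcohol level. The order matters. The tertiary acetate is removed first, giving 32, because in the forward sense it can be installed safely only when C2 is already sp2 and no enolate can expel the C3 oxygen. The C16 aldehyde goes back to diol 31 and this to acetonide 30. The enol acetate is traced to aldehyde 29, where the C3 oxygen is still an acetal oxygen, a poor leaving group that also cannot undergo retro-aldol cleavage. Aldehyde 29 comes from alcohol 28 and this from silyl ether 27. What is gained is a coupling product, 27, that carries only ethers and alkenes.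

**Fragment union, 27 to 12 and 26.** The C7–C8 bond is cut. It is the only bond in the chain that joins an sp2 carbon of fixed geometry to an unbranched sp3 carbon and at the same time separates the two stereocentres into fragments of nine and eleven carbons. Cutting C5–C6 instead would leave C3 and C10 in the same fragment, and cutting at C3 or C10 would mean forming a bond at a hindered stereocentre. The forward reaction has to join a primary radical from redox-active ester 12 to the alkenyl iodide 26 with retention of the E geometry and without radical rearrangement. The geometry problem is thereby moved out of the coupling and into the preparation of 26.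

**Tail, 12 back to 1.** The ester C–O bond of 12 is cut to acid 10 and the N-hydroxy imide 11. Acid 10 is traced by removal of one carbon (through ketene 9 and diazoketone 8) to acid 6, whose carboxyl carbon is C8. The C9–C10 bond of 6 is then cut by a [3,3] shift back to allylic acetate 3, which hands the configuration of an easily made carbinol centre to the hindered C10 and places the alkene at C11–C12 without ambiguity. Acetate 3 comes from alcohol 2 and this from the achiral enone 1 by enantioselective reduction. The forward sequence has to control one carbinol centre and transfer it suprafacially.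

**Head, 26 back to 13, 15 and 18.** The C7–I bond is cut to alkyne 24, so that the E geometry comes from a syn hydrometalation and the methyl group on C7 is already in place. Removal of the protecting groups leads through 23 to triol 22, and 22 is the double reduction product of hydroxy diester 21. In 21 the C2–C3 bond is cut by an aldol disconnection to α-keto ester 17 and the ketene silyl thioacetal 19 (from 18). This single catalytic step creates C3 and at once supplies the two-carbon C1–C2 arm beside the one-carbon C16 arm. The C3–C4 bond of 17 is cut to the Grignard reagent 16, made from bromide 14 and alcohol 13, and to oxalate 15.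

## Alternatives that were turned down

**Alternative 1:** The disconnection is the C10–C15 ring bond inside a C13 methyl ketone. In the forward step an engineered class 2 terpene cyclase protonates the terminal alkene of (E)-geranylacetone A1, the C10–C11 alkene closes the ring, and loss of the C12 proton gives (S)-dihydro-α-ionone A2.
- For it: one step from a bulk ketone would build the ring, set C10 and place the alkene. A haloform degradation of A2 would give acid 10 directly, so the tail would take about two steps instead of five and need no diazo compound. On step count for the tail this alternative is clearly stronger.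
- Against it: the cyclohexyl cation at C11 has several exits. It can lose a proton from the C11 methyl group or from C10, or be captured by the ketone oxygen. Which exit is taken, and the enantiomeric fold of the substrate, depend on an enzyme variant that would first have to be found and cannot be predicted from structure.
- Comparison: it addresses the tail only and says nothing about C3, the C6=C7 alkene or the fragment union. The chosen route offers instead a tail whose absolute configuration follows from a reduction model and a suprafacial shift with ordinary reagents, and a plan whose decisive C–C bond joins two finished halves. A2 could be fed into the chosen route at 10 if a suitable enzyme were at hand.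

**Alternative 2:** The disconnection is C9–C10. The forward step is the Ireland–Claisen rearrangement of the ketene silyl acetal (4 of the route) of (R)-2,4,4-trimethylcyclohex-2-en-1-yl acetate A3 to 2-[(1S)-2,6,6-trimethylcyclohex-2-en-1-yl]acetic acid A4. A3 and A4 are the same compounds as 3 and 6.
- For it: the shift is stereospecific, cannot give a regioisomer, and forms a bond next to a quaternary carbon without difficulty because it is intramolecular. On the question of C10 it is exactly as strong as the chosen route, which uses this very rearrangement as step 3.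
- Also for it: if A4 were reduced and used as a C8 electrophile or organoborane in a two-electron cross-coupling, the one-carbon homologation of steps 4 and 5 would be unnecessary. That is a real saving of two steps.
- Against it as the strategic centre: it settles one stereocentre and leaves the harder questions open, namely how the E-trisubstituted alkene is made and how the half containing C3 is attached. A linear continuation from A4 would have to build C6=C7 by olefination next to a methyl branch, where E/Z control is poor.
- Comparison: the chosen route keeps the rearrangement as a supporting step and pays for the homologation. In return the tail enters the union as a bench-stable carboxylic acid derivative, and the coupling needs no organolithium or borane.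

**Alternative 3:** No skeletal bond is cut. A lipase (a serine hydrolase such as Burkholderia cepacia lipase) with an enol ester acyl donor acetylates one diastereotopic hydroxymethyl arm of the triol A5, which already carries the complete C4–C15 side chain, and so fixes C3 in monoacetate A6.
- For it: no metal catalyst or low temperature is needed. The precursor is simple to make. The acetyl group lands on the arm that becomes the formyl carbon.
- Against it, structure: both arms of A5 are one-carbon arms, while the target needs two carbons (C2–C1) on one side. The free arm would have to be lengthened by one carbon after the desymmetrisation, next to a free tertiary hydroxyl.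
- Against it, mechanism: in A6 the acetyl group can migrate to the tertiary oxygen and on to the other arm, and each such passage inverts C3, so the centre is configurationally fragile until the free arm is changed. The enzyme must tell a hydroxyl from a long chain at a fully substituted carbon, which is harder to predict than a secondary centre. Since C10 is already present, the wrong isomer would be a diastereomer differing only at a remote centre and could hardly be removed.
- Comparison: A5 can only be made after the fragment union has been solved. The chosen route sets C3 by a catalytic C–C bond formation on a small fragment, where the enantiomeric purity can be checked before the halves are joined, and that step itself delivers the two-carbon arm.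

Key step: step 15

## Route

Step 1
Reactants: 1 2,4,4-trimethylcyclohex-2-en-1-one
Product: 2 (1R)-2,4,4-trimethylcyclohex-2-en-1-ol
Conditions: (S)-2-methyl-CBS-oxazaborolidine [(3aS)-1-methyl-3,3-diphenyltetrahydro-1H,3H-pyrrolo[1,2-c][1,3,2]oxazaborole] (10 mol %), BH3·SMe2, THF, −20 °C; MeOH quench
Reagents that add atoms: none
Why: Corey–Bakshi–Shibata reduction: the borane–oxazaborolidine complex binds the carbonyl anti to the larger, methyl-substituted alkenyl arm and delivers hydride in a 1,2 sense, which with the (S)-catalyst should give the 1R alcohol; the enone alkene is not reduced.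

Step 2
Reactants: 2 (1R)-2,4,4-trimethylcyclohex-2-en-1-ol
Product: 3 (1R)-2,4,4-trimethylcyclohex-2-en-1-yl acetate
Conditions: Ac2O, Et3N, DMAP (cat.), CH2Cl2, 0 °C to rt
Reagents that add atoms: acetic anhydride, CC(=O)OC(C)=O
Why: DMAP-catalysed acetylation of a secondary allylic alcohol; no bond to the stereocentre is touched, so the 1R configuration is kept.

Step 3
Reactants: 3 (1R)-2,4,4-trimethylcyclohex-2-en-1-yl acetate
Product: 6 2-[(1S)-2,6,6-trimethylcyclohex-2-en-1-yl]acetic acid, via ketene silyl acetal 4 (not isolated), via trimethylsilyl ester 5 (not isolated)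
Conditions: LDA, TMSCl/Et3N (internal quench), THF, −78 °C, then 60 °C; 1 M NaOH, then 1 M HCl
Reagents that add atoms: chlorotrimethylsilane, C[Si](C)(C)Cl (silicon of 4 and 5 only; none remains in 6)
Why: Ireland–Claisen rearrangement: 4 rearranges through a cyclic six-membered transition state in which the new C9–C10 bond forms on the ring face that carried the C–O bond, so the 1R carbinol centre becomes 1S at the new methine and the alkene moves to C11–C12; being intramolecular, the shift tolerates the neighbouring gem-dimethyl carbon, and hydrolysis of 5 frees the acid.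

Step 4
Reactants: 6 2-[(1S)-2,6,6-trimethylcyclohex-2-en-1-yl]acetic acid
Product: 8 1-diazo-3-[(1S)-2,6,6-trimethylcyclohex-2-en-1-yl]propan-2-one, via acid chloride 7 (not isolated)
Conditions: (COCl)2, DMF (cat.), CH2Cl2, 0 °C to rt; then TMSCHN2 (2 equiv), MeCN/THF, 0 °C
Reagents that add atoms: trimethylsilyldiazomethane, C[Si](C)(C)C=[N+]=[N-]; oxalyl chloride, ClC(=O)C(=O)Cl (chlorine of 7 only)
Why: First half of an Arndt–Eistert homologation: acid chloride 7 acylates the diazo carbon and chloride removes the silyl group to leave the diazoketone; the stereocentre is two bonds from the reacting carbon and cannot epimerise.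

Step 5
Reactants: 8 1-diazo-3-[(1S)-2,6,6-trimethylcyclohex-2-en-1-yl]propan-2-one
Product: 10 3-[(1S)-2,6,6-trimethylcyclohex-2-en-1-yl]propanoic acid, via ketene 9 (not isolated)
Conditions: PhCO2Ag (10 mol %), Et3N, THF/H2O (10:1), rt, dark
Reagents that add atoms: water, O
Why: Silver-promoted Wolff rearrangement: loss of nitrogen with 1,2-shift of the C9 methylene gives ketene 9, which water traps as the homologous acid; the migrating carbon is not the stereocentre, so C10 is unaffected.

Step 6
Reactants: 10 3-[(1S)-2,6,6-trimethylcyclohex-2-en-1-yl]propanoic acid; 11 N-hydroxyphthalimide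
Product: 12 1,3-dioxoisoindolin-2-yl 3-[(1S)-2,6,6-trimethylcyclohex-2-en-1-yl]propanoate
Conditions: N,N'-diisopropylcarbodiimide, DMAP (10 mol %), CH2Cl2, rt
Reagents that add atoms: none
Why: Carbodiimide (Steglich-type) esterification of an unhindered primary acid with the N-hydroxy imide; it gives the redox-active ester needed for single-electron decarboxylation.

Step 7
Reactants: 13 pent-3-yn-1-ol
Product: 14 5-bromopent-2-yne
Conditions: CBr4, PPh3, CH2Cl2, 0 °C
Reagents that add atoms: tetrabromomethane, BrC(Br)(Br)Br
Why: Appel bromination of a primary alcohol under neutral conditions; the internal alkyne is inert.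

Step 8
Reactants: 14 5-bromopent-2-yne; 15 dimethyl oxalate
Product: 17 methyl 2-oxohept-5-ynoate, via pent-3-ynylmagnesium bromide 16 (not isolated)
Conditions: Mg, THF, 40 °C; then added to 15 (2 equiv), THF/Et2O, −78 °C; 1 M HCl
Reagents that add atoms: magnesium, [Mg] (in 16 only)
Why: Grignard formation from the homopropargylic bromide and inverse addition to excess oxalate at low temperature; the magnesium hemiketal persists until the acidic quench, which prevents a second addition and gives the α-keto ester.

Step 9
Reactants: 18 S-tert-butyl thioacetate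
Product: 19 [1-(tert-butylsulfanyl)ethenyl]oxy(trimethyl)silane
Conditions: LDA, THF, −78 °C; TMSCl
Reagents that add atoms: chlorotrimethylsilane, C[Si](C)(C)Cl
Why: Kinetic deprotonation of the thioester and O-silylation of the lithium enolate give the ketene silyl thioacetal that serves as the acetate nucleophile in step 10.

Step 10
Reactants: 17 methyl 2-oxohept-5-ynoate; 19 [1-(tert-butylsulfanyl)ethenyl]oxy(trimethyl)silane
Product: 21 methyl (2R)-2-[2-(tert-butylsulfanyl)-2-oxoethyl]-2-hydroxyhept-5-ynoate, via trimethylsilyl ether 20 (not isolated)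
Conditions: Cu(OTf)2 (10 mol %), 2,2'-(propane-2,2-diyl)bis[(4R)-4-tert-butyl-4,5-dihydro-1,3-oxazole] (11 mol %), THF, −78 °C; then 1 M HCl, THF, rt
Reagents that add atoms: none
Why: Bis(oxazoline)–copper-catalysed Mukaiyama aldol addition to an α-keto ester: 17 chelates divalent copper through both carbonyl oxygens in a distorted square plane, one tert-butyl group of the ligand blocks one ketone face, and 19 adds to the open face (the re face with the (R,R)-ligand), which sets C3 as R; the silyl group passes to the new tertiary oxygen (20) and is removed by the acid work-up.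

Step 11
Reactants: 21 methyl (2R)-2-[2-(tert-butylsulfanyl)-2-oxoethyl]-2-hydroxyhept-5-ynoate
Product: 22 (3R)-3-(hydroxymethyl)oct-6-yne-1,3-diol
Conditions: LiAlH4, THF, 0 °C to rt; H2O/NaOH work-up
Reagents that add atoms: none
Why: LiAlH4 reduces both the methyl ester and the thioester to primary alcohols; C3 bears no hydrogen and cannot epimerise, and the isolated internal alkyne is not reduced at this temperature.

Step 12
Reactants: 22 (3R)-3-(hydroxymethyl)oct-6-yne-1,3-diol
Product: 23 2-[(4R)-2,2-dimethyl-4-(pent-3-yn-1-yl)-1,3-dioxolan-4-yl]ethan-1-ol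
Conditions: 2,2-dimethoxypropane, PPTS (cat.), acetone, rt
Reagents that add atoms: 2,2-dimethoxypropane, COC(C)(C)OC
Why: Acid-catalysed acetalisation under thermodynamic control: the five-membered dioxolane across the C16 and C3 oxygens is preferred over the six-membered acetal to the C1 oxygen, which would force a 1,3-diaxial methyl–alkyl contact, so the C1 hydroxyl stays free.

Step 13
Reactants: 23 2-[(4R)-2,2-dimethyl-4-(pent-3-yn-1-yl)-1,3-dioxolan-4-yl]ethan-1-ol
Product: 24 tert-butyl{2-[(4R)-2,2-dimethyl-4-(pent-3-yn-1-yl)-1,3-dioxolan-4-yl]ethoxy}dimethylsilane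
Conditions: TBSCl, imidazole, CH2Cl2, rt
Reagents that add atoms: tert-butyldimethylsilyl chloride, CC(C)(C)[Si](C)(C)Cl
Why: Silylation of the only free hydroxyl, a primary one.

Step 14
Reactants: 24 tert-butyl{2-[(4R)-2,2-dimethyl-4-(pent-3-yn-1-yl)-1,3-dioxolan-4-yl]ethoxy}dimethylsilane
Product: 26 tert-butyl{2-[(4R)-4-[(3E)-4-iodopent-3-en-1-yl]-2,2-dimethyl-1,3-dioxolan-4-yl]ethoxy}dimethylsilane, via alkenylzirconocene chloride 25 (not isolated)
Conditions: Cp2Zr(H)Cl (2.5 equiv), THF, 50 °C; then I2, THF, 0 °C
Reagents that add atoms: iodine, II; Cp2Zr(H)Cl, [H][Zr](Cl)(C1C=CC=C1)C1C=CC=C1 (zirconium of 25 only)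
Why: Hydrozirconation–iodination: Zr–H adds syn across the alkyne, and excess reagent with warming lets the regioisomers equilibrate towards zirconium on the less hindered, methyl-bearing C7 (25); iodinolysis of the C–Zr bond with retention gives the iodide, whose E geometry follows from the syn addition.

Step 15
Reactants: 12 1,3-dioxoisoindolin-2-yl 3-[(1S)-2,6,6-trimethylcyclohex-2-en-1-yl]propanoate; 26 tert-butyl{2-[(4R)-4-[(3E)-4-iodopent-3-en-1-yl]-2,2-dimethyl-1,3-dioxolan-4-yl]ethoxy}dimethylsilane
Product: 27 tert-butyl{2-[(4R)-2,2-dimethyl-4-{(3E)-4-methyl-6-[(1S)-2,6,6-trimethylcyclohex-2-en-1-yl]hex-3-en-1-yl}-1,3-dioxolan-4-yl]ethoxy}dimethylsilane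
Conditions: NiCl2·glyme [NiCl2(MeOCH2CH2OMe)] (15 mol %), 2,2'-bipyridine (18 mol %), AgNO3 (0.3 equiv), LiCl, DMF, Mg anode, reticulated vitreous carbon cathode, undivided cell, constant current, rt
Reagents that add atoms: none
Why: Nickel-electrocatalytic decarboxylative alkenylation of a redox-active ester with an alkenyl halide, a known cross-electrophile coupling, here applied to a primary ester and an α-methyl E-alkenyl iodide. Cathodic reduction of divalent nickel gives a low-valent bipyridine complex that adds oxidatively to the C7–I bond of 26 with retention, while single-electron transfer to 12 fragments it into carbon dioxide, phthalimide anion and the primary C8 radical. The radical is captured at nickel, and reductive elimination from trivalent nickel forms C7–C8; the magnesium anode supplies the electrons. No ring is closed and no stereocentre is created, and C3 and C10 are remote sp3 centres that the conditions do not touch. The step needs cross-coupling over homo-coupling and retention of the E geometry: the first rests on the different activation of the two partners (two-electron oxidative addition for the iodide, one-electron reduction for the ester) and on the silver-modified cathode, the second on the configurational stability of alkenylnickel species at room temperature. The C8 radical has only 4-exo or 5-endo closure onto the ring alkene open to it, so it should persist until capture. Acetonide, silyl ether and both trisubstituted alkenes are inert to the neutral reductive medium.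

Step 16
Reactants: 27 tert-butyl{2-[(4R)-2,2-dimethyl-4-{(3E)-4-methyl-6-[(1S)-2,6,6-trimethylcyclohex-2-en-1-yl]hex-3-en-1-yl}-1,3-dioxolan-4-yl]ethoxy}dimethylsilane
Product: 28 2-[(4R)-2,2-dimethyl-4-{(3E)-4-methyl-6-[(1S)-2,6,6-trimethylcyclohex-2-en-1-yl]hex-3-en-1-yl}-1,3-dioxolan-4-yl]ethan-1-ol
Conditions: TBAF, THF, 0 °C to rt
Reagents that add atoms: none
Why: Fluoride cleavage of the primary silyl ether; the acetonide and the alkenes are inert.

Step 17
Reactants: 28 2-[(4R)-2,2-dimethyl-4-{(3E)-4-methyl-6-[(1S)-2,6,6-trimethylcyclohex-2-en-1-yl]hex-3-en-1-yl}-1,3-dioxolan-4-yl]ethan-1-ol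
Product: 29 2-[(4R)-2,2-dimethyl-4-{(3E)-4-methyl-6-[(1S)-2,6,6-trimethylcyclohex-2-en-1-yl]hex-3-en-1-yl}-1,3-dioxolan-4-yl]acetaldehyde
Conditions: Dess–Martin periodinane, NaHCO3, CH2Cl2, 0 °C to rt
Reagents that add atoms: none
Why: Dess–Martin oxidation of a primary alcohol under buffered, non-basic conditions, chosen so that the β-alkoxy aldehyde does not lose the acetal oxygen.

Step 18
Reactants: 29 2-[(4R)-2,2-dimethyl-4-{(3E)-4-methyl-6-[(1S)-2,6,6-trimethylcyclohex-2-en-1-yl]hex-3-en-1-yl}-1,3-dioxolan-4-yl]acetaldehyde
Product: 30 (E)-2-[(4R)-2,2-dimethyl-4-{(3E)-4-methyl-6-[(1S)-2,6,6-trimethylcyclohex-2-en-1-yl]hex-3-en-1-yl}-1,3-dioxolan-4-yl]ethenyl acetate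
Conditions: Ac2O, Et3N, DMAP, THF, rt to 40 °C
Reagents that add atoms: acetic anhydride, CC(=O)OC(C)=O
Why: Enol acetate formation by O-acetylation of the aldehyde enolate: only C2 carries acidic hydrogens, the E isomer is favoured because the Z isomer would press the acetoxy group against the fully substituted C3, and the C3 oxygen is still an acetal oxygen, a poor leaving group, so β-elimination should not compete.

Step 19
Reactants: 30 (E)-2-[(4R)-2,2-dimethyl-4-{(3E)-4-methyl-6-[(1S)-2,6,6-trimethylcyclohex-2-en-1-yl]hex-3-en-1-yl}-1,3-dioxolan-4-yl]ethenyl acetate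
Product: 31 (1E,3R,6E)-3-hydroxy-3-(hydroxymethyl)-7-methyl-9-[(1S)-2,6,6-trimethylcyclohex-2-en-1-yl]nona-1,6-dien-1-yl acetate
Conditions: AcOH/H2O (4:1), 40 °C
Reagents that add atoms: none
Why: Mild aqueous acid hydrolysis of the acetonide through the stabilised dialkoxycarbenium ion at the acetal carbon, which forms far more easily than a cation at C3 or the solvolysis product of the enol acetate.

Step 20
Reactants: 31 (1E,3R,6E)-3-hydroxy-3-(hydroxymethyl)-7-methyl-9-[(1S)-2,6,6-trimethylcyclohex-2-en-1-yl]nona-1,6-dien-1-yl acetate
Product: 32 (1E,3R,6E)-3-formyl-3-hydroxy-7-methyl-9-[(1S)-2,6,6-trimethylcyclohex-2-en-1-yl]nona-1,6-dien-1-yl acetate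
Conditions: SO3·pyridine, DMSO, i-Pr2NEt, CH2Cl2, 0 °C
Reagents that add atoms: none
Why: Parikh–Doering oxidation: activated DMSO oxidises the primary hydroxyl and cannot oxidise the tertiary one, and unlike hypervalent iodine or periodate reagents it does not cleave the 1,2-diol.

Step 21
Reactants: 32 (1E,3R,6E)-3-formyl-3-hydroxy-7-methyl-9-[(1S)-2,6,6-trimethylcyclohex-2-en-1-yl]nona-1,6-dien-1-yl acetate
Product: 33 (1E,3R,6E)-3-formyl-7-methyl-9-[(1S)-2,6,6-trimethylcyclohex-2-en-1-yl]nona-1,6-diene-1,3-diyl diacetate
Conditions: Ac2O, DMAP, Et3N, CH2Cl2, rt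
Reagents that add atoms: acetic anhydride, CC(=O)OC(C)=O
Why: DMAP-catalysed acetylation of the tertiary hydroxyl; by now C2 is sp2 and C3 has no hydrogen, so neither enolisation nor β-elimination is possible, and both stereocentres are untouched.

## Compound list

1 | 2,4,4-trimethylcyclohex-2-en-1-one | CC1=CC(C)(C)CCC1=O | starting material
2 | (1R)-2,4,4-trimethylcyclohex-2-en-1-ol | O[C@@H]1CCC(C)(C)C=C1C | intermediate
3 | (1R)-2,4,4-trimethylcyclohex-2-en-1-yl acetate | CC(=O)O[C@@H]1CCC(C)(C)C=C1C | intermediate
4 | trimethyl({1-[(1R)-2,4,4-trimethylcyclohex-2-en-1-yl]oxyethenyl}oxy)silane (ketene silyl acetal) | C=C(O[Si](C)(C)C)O[C@@H]1CCC(C)(C)C=C1C | intermediate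
5 | trimethylsilyl 2-[(1S)-2,6,6-trimethylcyclohex-2-en-1-yl]acetate | C[Si](C)(C)OC(=O)C[C@@H]1C(C)=CCCC1(C)C | intermediate
6 | 2-[(1S)-2,6,6-trimethylcyclohex-2-en-1-yl]acetic acid | OC(=O)C[C@@H]1C(C)=CCCC1(C)C | intermediate
7 | 2-[(1S)-2,6,6-trimethylcyclohex-2-en-1-yl]acetyl chloride | ClC(=O)C[C@@H]1C(C)=CCCC1(C)C | intermediate
8 | 1-diazo-3-[(1S)-2,6,6-trimethylcyclohex-2-en-1-yl]propan-2-one | [N-]=[N+]=CC(=O)C[C@@H]1C(C)=CCCC1(C)C | intermediate
9 | 3-[(1S)-2,6,6-trimethylcyclohex-2-en-1-yl]prop-1-en-1-one (ketene) | O=C=CC[C@@H]1C(C)=CCCC1(C)C | intermediate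
10 | 3-[(1S)-2,6,6-trimethylcyclohex-2-en-1-yl]propanoic acid | OC(=O)CC[C@@H]1C(C)=CCCC1(C)C | intermediate
11 | N-hydroxyphthalimide | O=C1c2ccccc2C(=O)N1O | starting material
12 | 1,3-dioxoisoindolin-2-yl 3-[(1S)-2,6,6-trimethylcyclohex-2-en-1-yl]propanoate | O=C(CC[C@@H]1C(C)=CCCC1(C)C)ON1C(=O)c2ccccc2C1=O | intermediate
13 | pent-3-yn-1-ol | CC#CCCO | starting material
14 | 5-bromopent-2-yne | CC#CCCBr | intermediate
15 | dimethyl oxalate | COC(=O)C(=O)OC | starting material
16 | pent-3-yn-1-ylmagnesium bromide | CC#CCC[Mg]Br | intermediate
17 | methyl 2-oxohept-5-ynoate | CC#CCCC(=O)C(=O)OC | intermediate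
18 | S-tert-butyl thioacetate | CC(=O)SC(C)(C)C | starting material
19 | [1-(tert-butylsulfanyl)ethenyl]oxy(trimethyl)silane | C=C(O[Si](C)(C)C)SC(C)(C)C | intermediate
20 | methyl (2R)-2-[2-(tert-butylsulfanyl)-2-oxoethyl]-2-(trimethylsilyloxy)hept-5-ynoate | COC(=O)[C@](O[Si](C)(C)C)(CC(=O)SC(C)(C)C)CCC#CC | intermediate
21 | methyl (2R)-2-[2-(tert-butylsulfanyl)-2-oxoethyl]-2-hydroxyhept-5-ynoate | COC(=O)[C@](O)(CC(=O)SC(C)(C)C)CCC#CC | intermediate
22 | (3R)-3-(hydroxymethyl)oct-6-yne-1,3-diol | OC[C@](O)(CCO)CCC#CC | intermediate
23 | 2-[(4R)-2,2-dimethyl-4-(pent-3-yn-1-yl)-1,3-dioxolan-4-yl]ethan-1-ol | OCC[C@@](CO1)(CCC#CC)OC1(C)C | intermediate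
24 | tert-butyl{2-[(4R)-2,2-dimethyl-4-(pent-3-yn-1-yl)-1,3-dioxolan-4-yl]ethoxy}dimethylsilane | CC(C)(C)[Si](C)(C)OCC[C@@](CO1)(CCC#CC)OC1(C)C | intermediate
25 | chlorobis(cyclopentadienyl){(2E)-5-[(4R)-4-{2-[tert-butyl(dimethyl)silyl]oxyethyl}-2,2-dimethyl-1,3-dioxolan-4-yl]pent-2-en-2-yl}zirconium | CC(C)(C)[Si](C)(C)OCC[C@@](CO1)(CC/C=C(\C)[Zr](Cl)(C2C=CC=C2)C3C=CC=C3)OC1(C)C | intermediate
26 | tert-butyl{2-[(4R)-4-[(3E)-4-iodopent-3-en-1-yl]-2,2-dimethyl-1,3-dioxolan-4-yl]ethoxy}dimethylsilane | CC(C)(C)[Si](C)(C)OCC[C@@](CO1)(CC/C=C(\C)I)OC1(C)C | intermediate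
27 | tert-butyl{2-[(4R)-2,2-dimethyl-4-{(3E)-4-methyl-6-[(1S)-2,6,6-trimethylcyclohex-2-en-1-yl]hex-3-en-1-yl}-1,3-dioxolan-4-yl]ethoxy}dimethylsilane | CC(C)(C)[Si](C)(C)OCC[C@@](CO1)(CC/C=C(\C)CC[C@@H]2C(C)=CCCC2(C)C)OC1(C)C | intermediate
28 | 2-[(4R)-2,2-dimethyl-4-{(3E)-4-methyl-6-[(1S)-2,6,6-trimethylcyclohex-2-en-1-yl]hex-3-en-1-yl}-1,3-dioxolan-4-yl]ethan-1-ol | OCC[C@@](CO1)(CC/C=C(\C)CC[C@@H]2C(C)=CCCC2(C)C)OC1(C)C | intermediate
29 | 2-[(4R)-2,2-dimethyl-4-{(3E)-4-methyl-6-[(1S)-2,6,6-trimethylcyclohex-2-en-1-yl]hex-3-en-1-yl}-1,3-dioxolan-4-yl]acetaldehyde | O=CC[C@@](CO1)(CC/C=C(\C)CC[C@@H]2C(C)=CCCC2(C)C)OC1(C)C | intermediate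
30 | (E)-2-[(4R)-2,2-dimethyl-4-{(3E)-4-methyl-6-[(1S)-2,6,6-trimethylcyclohex-2-en-1-yl]hex-3-en-1-yl}-1,3-dioxolan-4-yl]ethenyl acetate | CC(=O)O/C=C/[C@@](CO1)(CC/C=C(\C)CC[C@@H]2C(C)=CCCC2(C)C)OC1(C)C | intermediate
31 | (1E,3R,6E)-3-hydroxy-3-(hydroxymethyl)-7-methyl-9-[(1S)-2,6,6-trimethylcyclohex-2-en-1-yl]nona-1,6-dien-1-yl acetate | CC(=O)O/C=C/[C@@](CO)(CC/C=C(\C)CC[C@@H]1C(C)=CCCC1(C)C)O | intermediate
32 | (1E,3R,6E)-3-formyl-3-hydroxy-7-methyl-9-[(1S)-2,6,6-trimethylcyclohex-2-en-1-yl]nona-1,6-dien-1-yl acetate | CC(=O)O/C=C/[C@@](C=O)(CC/C=C(\C)CC[C@@H]1C(C)=CCCC1(C)C)O | intermediate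
33 | (1E,3R,6E)-3-formyl-7-methyl-9-[(1S)-2,6,6-trimethylcyclohex-2-en-1-yl]nona-1,6-diene-1,3-diyl diacetate | CC(=O)O/C=C/[C@@](C=O)(CC/C=C(\C)CC[C@@H]1C(C)=CCCC1(C)C)OC(C)=O | target

## Step count and least certain steps

Total: 21 steps (tail 6, head 8 including the preparation of 19, fragment union 1, end game 6). Longest linear sequence: 14 steps, from 13 to 33 through steps 7, 8 and 10–21.

**Step 15 (key step).** The redox-active ester may be used up by reductive homocoupling or by hydrogen abstraction of the C8 radical, and radical capture at the α-methyl-substituted alkenylnickel centre may be slow enough for proto-deiodination of 26 to take over. The fallback is a two-electron sp3–sp2 coupling that sets out from acid 6, whose carboxyl carbon is C8, and thereby bypasses steps 4–6. Reduction with LiAlH4 would give 2-[(1S)-2,6,6-trimethylcyclohex-2-en-1-yl]ethan-1-ol F1, and I2/PPh3/imidazole the iodide (6S)-6-(2-iodoethyl)-1,5,5-trimethylcyclohex-1-ene F2. Lithium–iodine exchange with t-BuLi and capture by 9-methoxy-9-BBN would give the lithium B-alkyl-B-methoxy-9-borabicyclo[3.3.1]nonane borate F3, which is coupled in the same flask with 26 under Pd(dppf)Cl2 and aqueous K3PO4 in DMF (B-alkyl Suzuki–Miyaura coupling, retention at the alkenyl carbon). The route is rejoined at 27.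

**Step 14.** Hydrozirconation may proceed without sufficient regiocontrol, since a methyl group and an unbranched methylene flank the alkyne and differ only modestly in size; zirconium at C6 would lead to a regioisomeric iodide that is hard to remove and would be carried into the coupling.

**Step 19.** Acetal hydrolysis may be accompanied by solvolysis of the enol acetate or by ionisation at the allylic tertiary C3–O bond. The fallback sets out from 27, avoids acid treatment of any enol acetate, and also bypasses step 18. Aqueous HCl in THF would remove silyl ether and acetonide together to give (3R,6E)-3-(hydroxymethyl)-7-methyl-9-[(1S)-2,6,6-trimethylcyclohex-2-en-1-yl]non-6-ene-1,3-diol F4. Oxidation of both primary hydroxyls (SO3·pyridine, DMSO, i-Pr2NEt) would give (2R,5E)-2-hydroxy-6-methyl-2-(2-oxoethyl)-8-[(1S)-2,6,6-trimethylcyclohex-2-en-1-yl]oct-5-enal F5. Treatment with Ac2O/Et3N, with DMAP added only afterwards, should first form the enol acetate from the single enolisable aldehyde and then acetylate the tertiary hydroxyl, rejoining the route at 33. This path is three steps instead of six but places an enolisable aldehyde β to the C3 oxygen, which is why it is held in reserve.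

**Step 10.** Facial discrimination may be insufficient: the pent-3-ynyl chain is larger than the methyl group of the pyruvate esters for which this catalyst performs best, and that may lower the enantiomeric purity at C3. The fallback sets C3 by epoxidation and sets out from 17.
- Wittig methylenation (Ph3P=CH2) would give methyl 2-methylidenehept-5-ynoate F6, and DIBAL-H reduction 2-methylidenehept-5-yn-1-ol F7.
- Sharpless asymmetric epoxidation (Ti(OiPr)4, L-(+)-diisopropyl tartrate, t-BuOOH, molecular sieves) would give [(2S)-2-(pent-3-yn-1-yl)oxiran-2-yl]methanol F8.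
- Opening at the unsubstituted epoxide carbon with vinylmagnesium bromide and CuI would give (2R)-2-(pent-3-yn-1-yl)pent-4-ene-1,2-diol F9.
- Ozonolysis of the terminal alkene, which reacts faster than the internal alkyne, with NaBH4 work-up rejoins the route at 22.

**Step 5.** The diazoketone may be diverted into intramolecular cyclopropanation of the ring alkene, which lies γ,δ to the carbonyl, by a metal carbenoid instead of undergoing the 1,2-shift. The fallback avoids diazo compounds and sets out from 6. Methylation (MeI, K2CO3, DMF) would give methyl 2-[(1S)-2,6,6-trimethylcyclohex-2-en-1-yl]acetate F10. Kowalski ester homologation (CH2Br2, lithium tetramethylpiperidide, then LiHMDS and s-BuLi, then acidic methanol) would give methyl 3-[(1S)-2,6,6-trimethylcyclohex-2-en-1-yl]propanoate F11. Saponification (LiOH, THF/H2O) rejoins the route at 10.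

## Further compounds

F1 | step 15 | 2-[(1S)-2,6,6-trimethylcyclohex-2-en-1-yl]ethan-1-ol | OCC[C@@H]1C(C)=CCCC1(C)C
F2 | step 15 | (6S)-6-(2-iodoethyl)-1,5,5-trimethylcyclohex-1-ene | ICC[C@@H]1C(C)=CCCC1(C)C
F3 | step 15 | lithium B-methoxy-B-{2-[(1S)-2,6,6-trimethylcyclohex-2-en-1-yl]ethyl}-9-borabicyclo[3.3.1]nonane borate | [Li+].CO[B-]1(CC[C@@H]2C(C)=CCCC2(C)C)C3CCCC1CCC3
F4 | step 19 | (3R,6E)-3-(hydroxymethyl)-7-methyl-9-[(1S)-2,6,6-trimethylcyclohex-2-en-1-yl]non-6-ene-1,3-diol | OCC[C@@](CO)(CC/C=C(\C)CC[C@@H]1C(C)=CCCC1(C)C)O
F5 | step 19 | (2R,5E)-2-hydroxy-6-methyl-2-(2-oxoethyl)-8-[(1S)-2,6,6-trimethylcyclohex-2-en-1-yl]oct-5-enal | O=CC[C@@](C=O)(CC/C=C(\C)CC[C@@H]1C(C)=CCCC1(C)C)O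
F6 | step 10 | methyl 2-methylidenehept-5-ynoate | COC(=O)C(=C)CCC#CC
F7 | step 10 | 2-methylidenehept-5-yn-1-ol | OCC(=C)CCC#CC
F8 | step 10 | [(2S)-2-(pent-3-yn-1-yl)oxiran-2-yl]methanol | OC[C@@]1(CCC#CC)CO1
F9 | step 10 | (2R)-2-(pent-3-yn-1-yl)pent-4-ene-1,2-diol | OC[C@](O)(CC=C)CCC#CC
F10 | step 5 | methyl 2-[(1S)-2,6,6-trimethylcyclohex-2-en-1-yl]acetate | COC(=O)C[C@@H]1C(C)=CCCC1(C)C
F11 | step 5 | methyl 3-[(1S)-2,6,6-trimethylcyclohex-2-en-1-yl]propanoate | COC(=O)CC[C@@H]1C(C)=CCCC1(C)C
A1 | alternative 1 | (E)-geranylacetone, (5E)-6,10-dimethylundeca-5,9-dien-2-one | CC(=O)CC/C=C(\C)CCC=C(C)C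
A2 | alternative 1 | (S)-dihydro-α-ionone, 4-[(1S)-2,6,6-trimethylcyclohex-2-en-1-yl]butan-2-one | CC(=O)CC[C@@H]1C(C)=CCCC1(C)C
A3 | alternative 2 | (1R)-2,4,4-trimethylcyclohex-2-en-1-yl acetate (identical with 3) | CC(=O)O[C@@H]1CCC(C)(C)C=C1C
A4 | alternative 2 | 2-[(1S)-2,6,6-trimethylcyclohex-2-en-1-yl]acetic acid (identical with 6) | OC(=O)C[C@@H]1C(C)=CCCC1(C)C
A5 | alternative 3 | 2-{(3E)-4-methyl-6-[(1S)-2,6,6-trimethylcyclohex-2-en-1-yl]hex-3-en-1-yl}propane-1,2,3-triol | OCC(O)(CO)CC/C=C(\C)CC[C@@H]1C(C)=CCCC1(C)C
A6 | alternative 3 | (2R,5E)-2-hydroxy-2-(hydroxymethyl)-6-methyl-8-[(1S)-2,6,6-trimethylcyclohex-2-en-1-yl]oct-5-en-1-yl acetate | OC[C@@](COC(C)=O)(CC/C=C(\C)CC[C@@H]1C(C)=CCCC1(C)C)O
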